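Ring A is cut at C2–C3. Because the C2 hydroxyl lies 1,3 to the quaternary C4, ring A can be closed by a type 2 carbonyl-ene reaction between a C2 aldehyde, carried on a two-carbon arm at C10, and an isopropenyl group at C5. Ring B, with the C8 methyl on the C7=C8 alkene and the C5 stereocentre, maps onto (R)-carvone. In one operation Me2AlCl forges C2–C3, closes trans-fused ring A, creates the C2 carbinol (axial, inverted in the next step) and leaves a C4 exocyclic methylene for C18 and C19. The precursor is 6,6-dialkylated (R)-carvone: C10 methyl cis and 2-oxoethyl arm trans to the isopropenyl group, C9 enone intact.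

Key step: step 5

Remark: labdane numbering is used for all intermediates (carvone C6 becomes C10; α is the face of H-5, β the face of the C10 methyl), and a centre that the next step destroys is drawn as its expected major epimer or left undefined.

Step 1
Reactants: 1 (R)-(−)-carvone; 2 iodomethane
Product: 4 methylated carvone ((5R,6S)-6-methylcarvone; the 6-epimer serves equally), via carvone lithium enolate 3 (not isolated)
Conditions: LiN(iPr)2, THF, −78 °C; then MeI, −78 to 0 °C
Reagents that add atoms: iodomethane, CI
Why: Kinetic deprotonation by the hindered amide removes an α′ proton (carvone C6, the future C10) to give the cross-conjugated enolate, whose SN2 methylation (enolate alkylation) installs C20; the new centre is flattened again in step 2, so its configuration does not matter.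

Step 2
Reactants: 4 methylated carvone; 5 ethyl bromoacetate
Product: 7 keto ester (C10 methyl cis and CH2CO2Et arm trans to the isopropenyl group), via methylcarvone lithium enolate 6 (not isolated)
Conditions: LiN(iPr)2, THF, −78 °C; then BrCH2CO2Et, DMPU, −78 to −20 °C
Reagents that add atoms: ethyl bromoacetate, CCOC(=O)CBr
Why: Enolate alkylation of the tetrasubstituted α′ enolate: the adjacent isopropenyl group turns pseudoaxial to escape allylic strain with the enolate methyl and shields one face, so the bromoacetate enters anti to it and the quaternary C10 is set with the methyl cis and the ester arm trans to the isopropenyl group, as closure to a trans-decalin requires.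

Step 3
Reactants: 7 keto ester
Product: 8 diol (primary alcohol on the C10 arm; C9 carbinol as epimer mixture)
Conditions: LiAlH4, Et2O, 0 °C
Reagents that add atoms: none
Why: LiAlH4 reduces the ester to the primary alcohol and the conjugated ketone in 1,2 fashion; the C9 carbinol epimers converge again in step 4, and the isolated isopropenyl alkene is inert to hydride.

Step 4
Reactants: 8 diol
Product: 9 keto aldehyde (ene precursor)
Conditions: (COCl)2, DMSO, CH2Cl2, −78 °C; then Et3N, −78 to 0 °C
Reagents that add atoms: none
Why: Swern oxidation turns both hydroxyls into carbonyls under cold, non-acidic conditions that neither isomerise the isopropenyl group nor trigger premature closure, and the aldehyde carries no α-stereocentre that could be lost.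

Step 5
Reactants: 9 keto aldehyde
Product: 10 2β-hydroxy enone (trans-decalin; 5α-H; 10β-CH3; C9 ketone conjugated to C7=C8; exocyclic C4=CH2; axial C2–OH)
Conditions: Me2AlCl (2.2 equiv), CH2Cl2, −78 to −20 °C; then 1 M HCl, 0 °C
Reagents that add atoms: none
Why: Me2AlCl binds the aldehyde oxygen anti to C1, and the terminal carbon of the isopropenyl group (C3) attacks C2 while a hydrogen of the isopropenyl methyl passes to the aluminium-bound oxygen through a six-membered array, any positive charge at C4 being fleeting; the alkoxide then loses methane, which keeps the medium non-protic and prevents alkene migration. The closest known reaction type is the alkylaluminium halide-promoted type 2 intramolecular carbonyl-ene cyclisation of δ,ε-unsaturated aldehydes to 3-methylenecyclohexanols. Ring A closes as a six-membered ring, exo with respect to the carbonyl and endo with respect to the alkene (ene unit tethered through its central carbon C4), over a chair in which the C10 arm and the C5 isopropenyl group are both equatorial on ring B, so the fusion is trans and no new fusion stereocentre is made. At C2 the hydrogen transfer requires the C=O bond to lie gauche to C3–C4, which means axial on the chair, so the carbinol is expected mainly axial (2β), the syn-axial C10 methyl eroding but not overturning this preference; any equatorial epimer formed alongside is compound 12 itself, is separated and rejoins the route after step 6, so the route does not hinge on this ratio. Chemoselectivity for the aldehyde rests on the C9 ketone being conjugated and wedged between the quaternary C10 and the C8 methyl, and regioselectivity for the exocyclic alkene on the fact that only the methyl hydrogens, not H-5 on the opposite face, can reach the axial oxygen.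

Step 6
Reactants: 10 2β-hydroxy enone
Product: 12 2α-hydroxy enone (equatorial C2–OH), via inverted nitrobenzoate 11 (not isolated)
Conditions: PPh3, DIAD, 4-O2NC6H4CO2H, toluene, 0 °C to rt; then K2CO3, MeOH, rt
Reagents that add atoms: 4-nitrobenzoic acid, OC(=O)c1ccc(cc1)[N+](=O)[O-]
Why: Mitsunobu reaction: the axial 2β-hydroxyl is activated as an oxyphosphonium ion and displaced by 4-nitrobenzoate with SN2 inversion from the unhindered equatorial direction, and mild methanolysis in the same flask frees the equatorial 2α-alcohol required by the target.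

Step 7
Reactants: 12 2α-hydroxy enone
Product: 13 2α-silyl ether
Conditions: TBSCl, imidazole, DMF, rt
Reagents that add atoms: tert-butyldimethylsilyl chloride, CC(C)(C)[Si](C)(C)Cl
Why: Silyl ether formation on the unhindered equatorial secondary alcohol gives a group that withstands the Lewis acid, the strong bases and the hydrides of steps 9 to 16 and is removed together with the C19 silyl ether at the end.

Step 8
Reactants: 13 2α-silyl ether
Product: 14 spiro-epoxide (oxirane on C4 and C19; oxygen on the α face)
Conditions: mCPBA, NaHCO3, CH2Cl2, 0 °C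
Reagents that add atoms: 3-chloroperbenzoic acid, OOC(=O)c1cccc(Cl)c1
Why: Prilezhaev epoxidation is chemoselective for the electron-rich 1,1-disubstituted C4=CH2 alkene because the C7=C8 alkene is deactivated by conjugation with the C9 ketone; the peracid should approach from the α face away from the axial C10 methyl, but the epoxide configuration is erased in step 9.

Step 9
Reactants: 14 spiro-epoxide
Product: 15 C4 carbaldehyde (C4–H epimers)
Conditions: BF3·OEt2 (0.3 equiv), CH2Cl2, −78 °C
Reagents that add atoms: none
Why: Meinwald rearrangement: BF3 opens the epoxide at the tertiary C4–O bond and a 1,2-hydride shift from the oxirane CH2 delivers the C4 carbaldehyde, whose C4 epimers are both funnelled into one enolate in step 10.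

Step 10
Reactants: 15 C4 carbaldehyde; 2 iodomethane
Product: 17 quaternary aldehyde (4α-methyl and 4β-formyl), via potassium enolate 16 (not isolated)
Conditions: KOtBu (1.1 equiv), MeI (5 equiv), THF, −20 to 0 °C
Reagents that add atoms: iodomethane, CI
Why: C-Alkylation of the exocyclic aldehyde enolate (enolate alkylation of an α-branched aldehyde): the β face of C4 is screened by the syn-axial C10 methyl, so MeI enters equatorially from the α face and the quaternary C4 is set with C18 α and the formyl carbon (C19) β-axial, while the enone, whose γ-hydrogens are far less acidic than the aldehyde α-hydrogen, is left alone by one equivalent of base.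

Step 11
Reactants: 17 quaternary aldehyde
Product: 18 C19 alcohol
Conditions: NaBH4, MeOH/THF, −40 to 0 °C
Reagents that add atoms: none
Why: Borohydride reduction is chemoselective for the aldehyde because the C9 ketone is conjugated and wedged between the quaternary C10 and the C8 methyl; no stereocentre is formed.

Step 12
Reactants: 18 C19 alcohol
Product: 19 bis-silyl ether enone
Conditions: TBSCl, imidazole, DMAP (cat.), DMF, 40 °C
Reagents that add atoms: tert-butyldimethylsilyl chloride, CC(C)(C)[Si](C)(C)Cl
Why: Silylation of the neopentyl but primary C19 hydroxyl completes a protecting-group pattern in which only the future C15 hydroxyl will be free for acetylation.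

Step 13
Reactants: 19 bis-silyl ether enone; 20 methyltriphenylphosphonium bromide
Product: 21 diene (C7=C8–C9=C11H2)
Conditions: Ph3PCH3Br, KOtBu, toluene, 90 °C
Reagents that add atoms: methyltriphenylphosphonium bromide, C[P+](c1ccccc1)(c1ccccc1)c1ccccc1.[Br-]
Why: Wittig methylenation with the small ylide Ph3P=CH2 at elevated temperature is the established way to olefinate hindered ketones that cannot be enolised towards the quaternary centre, and it installs C11 as the terminus of the diene.

Step 14
Reactants: 21 diene; 22 bromoacetone
Product: 24 methyl ketone (9α-H; C9–CH2CH2COCH3), via homoallylic borane 23 (not isolated)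
Conditions: 9-BBN (1.1 equiv), THF, 0 to 50 °C; then BrCH2COCH3, potassium 2,6-di-tert-butylphenoxide, THF, 0 °C to rt
Reagents that add atoms: bromoacetone, CC(=O)CBr
Why: 9-BBN hydroborates only the 1,1-disubstituted diene terminus, placing boron on C11 and hydrogen on C9 from the α face opposite the axial C10 methyl (9α-H and a β-equatorial side chain), and the resulting B-alkyl-9-BBN then alkylates the bromoacetone enolate through a borate whose primary alkyl group migrates from boron to carbon with loss of bromide (α-alkylation of α-halo ketones by organoboranes), which adds C12, C13 and C16 without any displacement at the hindered C11.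

Step 15
Reactants: 24 methyl ketone; 25 triethyl phosphonoacetate
Product: 26 ethyl (E)-enoate
Conditions: (EtO)2P(O)CH2CO2Et, NaH, THF, 0 °C to reflux
Reagents that add atoms: triethyl phosphonoacetate, CCOC(=O)CP(=O)(OCC)OCC
Why: Horner–Wadsworth–Emmons olefination of the methyl ketone: reversible addition and elimination through the less crowded oxaphosphetane favours the E-enoate, in which the chain is trans to the ester, and the minor Z isomer is separable by chromatography.

Step 16
Reactants: 26 ethyl (E)-enoate
Product: 27 (E)-allylic alcohol
Conditions: iBu2AlH, CH2Cl2, −78 °C; then aq. potassium sodium tartrate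
Reagents that add atoms: none
Why: iBu2AlH reduces the conjugated ester in 1,2 fashion to the allylic alcohol at low temperature without touching the alkenes or the silyl ethers, so the E geometry is retained.

Step 17
Reactants: 27 (E)-allylic alcohol; 28 acetic anhydride
Product: 29 bis-silylated acetate
Conditions: Ac2O, pyridine, DMAP (cat.), CH2Cl2, 0 °C to rt
Reagents that add atoms: acetic anhydride, CC(=O)OC(C)=O
Why: Acylation (DMAP-catalysed esterification) of the only free hydroxyl, the primary allylic C15–OH, gives the acetate while both other oxygens remain silylated.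

Step 18
Reactants: 29 bis-silylated acetate
Product: 30 CNP0165423.1 (target)
Conditions: HF·pyridine, pyridine, THF, 0 °C to rt
Reagents that add atoms: none
Why: Fluoride-driven desilylation with pyridine-buffered HF cleaves both silyl ethers through the strong Si–F bond under conditions too mild to hydrolyse or ionise the allylic acetate or to move the trisubstituted alkenes, and no stereocentre is touched.

Compound list

1 | (R)-(−)-carvone, (5R)-2-methyl-5-(prop-1-en-2-yl)cyclohex-2-en-1-one | CC1=CC[C@H](CC1=O)C(C)=C | starting material
2 | iodomethane | CI | starting material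
3 | lithium enolate of carvone (cross-conjugated, C1–C6 of carvone) | CC1=CC[C@H](C=C1O[Li])C(C)=C | intermediate
4 | (5R,6S)-2,6-dimethyl-5-(prop-1-en-2-yl)cyclohex-2-en-1-one (6-methylcarvone, trans epimer drawn; cis epimer equally useful) | O=C1C(C)=CC[C@@H](C(C)=C)[C@@H]1C | intermediate
5 | ethyl bromoacetate | CCOC(=O)CBr | starting material
6 | lithium enolate of 6-methylcarvone | CC1=CC[C@H](C(C)=C1O[Li])C(C)=C | intermediate
7 | ethyl 2-[(1S,6S)-1,3-dimethyl-2-oxo-6-(prop-1-en-2-yl)cyclohex-3-en-1-yl]acetate | O=C1C(C)=CC[C@@H](C(C)=C)[C@]1(C)CC(=O)OCC | intermediate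
8 | 2-[(1S,6S)-2-hydroxy-1,3-dimethyl-6-(prop-1-en-2-yl)cyclohex-3-en-1-yl]ethanol (carbinol epimers) | OC1C(C)=CC[C@@H](C(C)=C)[C@]1(C)CCO | intermediate
9 | 2-[(1S,6S)-1,3-dimethyl-2-oxo-6-(prop-1-en-2-yl)cyclohex-3-en-1-yl]acetaldehyde | O=C1C(C)=CC[C@@H](C(C)=C)[C@]1(C)CC=O | intermediate
10 | (4aS,7R,8aS)-7-hydroxy-2,8a-dimethyl-5-methylidene-4a,5,6,7,8,8a-hexahydronaphthalen-1(4H)-one (2β-OH, axial) | O=C1C(C)=CC[C@H]2C(=C)C[C@@H](O)C[C@]12C | intermediate
11 | 2α-(4-nitrobenzoyloxy) enone (4-nitrobenzoate of 12) | O=C1C(C)=CC[C@H]2C(=C)C[C@H](OC(=O)c3ccc(cc3)[N+](=O)[O-])C[C@]12C | intermediate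
12 | (4aS,7S,8aS)-7-hydroxy-2,8a-dimethyl-5-methylidene-4a,5,6,7,8,8a-hexahydronaphthalen-1(4H)-one (2α-OH, equatorial) | O=C1C(C)=CC[C@H]2C(=C)C[C@H](O)C[C@]12C | intermediate
13 | 2α-(tert-butyldimethylsilyloxy) derivative of 12 | O=C1C(C)=CC[C@H]2C(=C)C[C@H](O[Si](C)(C)C(C)(C)C)C[C@]12C | intermediate
14 | 4,19-epoxide of 13 (spiro-oxirane at C4, oxygen α) | O=C1C(C)=CC[C@H]2[C@@]3(CO3)C[C@H](O[Si](C)(C)C(C)(C)C)C[C@]12C | intermediate
15 | 2α-silyloxy enone with a formyl group and a hydrogen at C4 (C4 epimers) | O=C1C(C)=CC[C@H]2C(C=O)C[C@H](O[Si](C)(C)C(C)(C)C)C[C@]12C | intermediate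
16 | potassium enolate of 15 (exocyclic C4=CH–OK) | O=C1C(C)=CC[C@H]2C(=CO[K])C[C@H](O[Si](C)(C)C(C)(C)C)C[C@]12C | intermediate
17 | 2α-silyloxy-4α-methyl-4β-formyl enone | O=C1C(C)=CC[C@H]2[C@@](C)(C=O)C[C@H](O[Si](C)(C)C(C)(C)C)C[C@]12C | intermediate
18 | 2α-silyloxy-4α-methyl-4β-(hydroxymethyl) enone | O=C1C(C)=CC[C@H]2[C@@](C)(CO)C[C@H](O[Si](C)(C)C(C)(C)C)C[C@]12C | intermediate
19 | 2α,19-bis(tert-butyldimethylsilyloxy) enone | O=C1C(C)=CC[C@H]2[C@@](C)(CO[Si](C)(C)C(C)(C)C)C[C@H](O[Si](C)(C)C(C)(C)C)C[C@]12C | intermediate
20 | methyltriphenylphosphonium bromide | C[P+](c1ccccc1)(c1ccccc1)c1ccccc1.[Br-] | starting material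
21 | 2α,19-bis(silyloxy) 7,9(11)-diene (exocyclic C9=C11H2) | C=C1C(C)=CC[C@H]2[C@@](C)(CO[Si](C)(C)C(C)(C)C)C[C@H](O[Si](C)(C)C(C)(C)C)C[C@]12C | intermediate
22 | bromoacetone | CC(=O)CBr | starting material
23 | B-(C11-alkyl)-9-borabicyclo[3.3.1]nonane (9α-H, C11–B) | C1CCC2CCCC1B2C[C@H]1C(C)=CC[C@H]2[C@@](C)(CO[Si](C)(C)C(C)(C)C)C[C@H](O[Si](C)(C)C(C)(C)C)C[C@]12C | intermediate
24 | 2α,19-bis(silyloxy)-14,15-dinorlabd-7-en-13-one | CC(=O)CC[C@H]1C(C)=CC[C@H]2[C@@](C)(CO[Si](C)(C)C(C)(C)C)C[C@H](O[Si](C)(C)C(C)(C)C)C[C@]12C | intermediate
25 | triethyl phosphonoacetate | CCOC(=O)CP(=O)(OCC)OCC | starting material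
26 | ethyl 2α,19-bis(silyloxy)labda-7,13E-dien-15-oate | CCOC(=O)/C=C(\C)CC[C@H]1C(C)=CC[C@H]2[C@@](C)(CO[Si](C)(C)C(C)(C)C)C[C@H](O[Si](C)(C)C(C)(C)C)C[C@]12C | intermediate
27 | 2α,19-bis(silyloxy)labda-7,13E-dien-15-ol | OC/C=C(\C)CC[C@H]1C(C)=CC[C@H]2[C@@](C)(CO[Si](C)(C)C(C)(C)C)C[C@H](O[Si](C)(C)C(C)(C)C)C[C@]12C | intermediate
28 | acetic anhydride | CC(=O)OC(C)=O | starting material
29 | 2α,19-bis(silyloxy)labda-7,13E-dien-15-yl acetate | CC(=O)OC/C=C(\C)CC[C@H]1C(C)=CC[C@H]2[C@@](C)(CO[Si](C)(C)C(C)(C)C)C[C@H](O[Si](C)(C)C(C)(C)C)C[C@]12C | intermediate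
30 | CNP0165423.1, 2α,19-dihydroxylabda-7,13E-dien-15-yl acetate | CC(=O)OC/C=C(\C)CC[C@H]1C(C)=CC[C@H]2[C@@](C)(CO)C[C@H](O)C[C@]12C | target

Total steps: 18. Longest linear sequence: 18 steps (fully linear from 1 to 30).

Steps most likely to fail

Step 5. The closure may leave the concerted path: the C4 cation is then trapped by chloride or loses a ring proton to give endocyclic alkene isomers, or the aluminium reagent transfers a methyl group to the aldehyde. The fallback forms the same C2–C3 bond by Nozaki–Hiyama allylation instead of the ene reaction. It sets out from keto ester 7: ene-type chlorination of the isopropenyl methyl (Ca(OCl)2, solid CO2, CH2Cl2/H2O, 0 °C; the enone alkene is inert) gives the allylic chloride keto ester F1. Reduction of ester and ketone with iBu2AlH (CH2Cl2, −78 °C) gives the chloro diol F2, and Swern oxidation gives the chloro keto aldehyde F3. CrCl2 (THF, rt) then closes ring A by allylation of the aldehyde through the terminal alkene carbon, which leaves the same exocyclic C4 methylene. The fallback returns to the route at 10; any C2 epimer is 12, and both are handled as in step 6.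

Step 14. The hindered borane may fail to form the borate with the bromoacetone enolate, or may transfer its alkyl group too slowly, so that the bromoketone is consumed by condensation with itself. The fallback is a stepwise alkylation that sets out from diene 21 through borane 23. Oxidation (NaOH, H2O2) gives the C11 alcohol F6, and I2, PPh3 and imidazole convert it into the C11 iodide F7. The weakly basic sodium enolate of ethyl acetoacetate (NaH, DMF, 60 °C) is alkylated to the β-keto ester F8. Saponification and decarboxylation (KOH, aqueous MeOH, 50 °C; then citric acid, 40 °C) return to methyl ketone 24.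

Step 10. The hindered aldehyde enolate may be methylated on oxygen, or the base may deprotonate the enone at C6 and methylate C8. The fallback replaces enolate alkylation by cyclopropanation and sets out from aldehyde 15. TMSCl, Et3N and NaI (MeCN, rt) give the trimethylsilyl enol ether F4. Simmons–Smith cyclopropanation (Et2Zn, CH2I2, CH2Cl2, 0 °C) from the open α face gives the siloxycyclopropane F5. K2CO3 in MeOH removes the silyl group and the cyclopropanolate opens at its unsubstituted CH2, which becomes the 4α-methyl group, returning to aldehyde 17.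

Further compounds

F1 | step 5 | ethyl 2-[(1S,6R)-6-(3-chloroprop-1-en-2-yl)-1,3-dimethyl-2-oxocyclohex-3-en-1-yl]acetate | O=C1C(C)=CC[C@@H](C(CCl)=C)[C@]1(C)CC(=O)OCC
F2 | step 5 | chloro diol (reduced F1; carbinol epimers) | OC1C(C)=CC[C@@H](C(CCl)=C)[C@]1(C)CCO
F3 | step 5 | chloro keto aldehyde (allylic chloride analogue of 9) | O=C1C(C)=CC[C@@H](C(CCl)=C)[C@]1(C)CC=O
F4 | step 10 | trimethylsilyl enol ether of aldehyde 15 | O=C1C(C)=CC[C@H]2C(=CO[Si](C)(C)C)C[C@H](O[Si](C)(C)C(C)(C)C)C[C@]12C
F5 | step 10 | spiro siloxycyclopropane at C4 (new CH2 on the α face) | O=C1C(C)=CC[C@H]2[C@]3(CC3O[Si](C)(C)C)C[C@H](O[Si](C)(C)C(C)(C)C)C[C@]12C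
F6 | step 14 | 2α,19-bis(silyloxy)drim-7-en-11-ol type C11 alcohol (9α-H) | OC[C@H]1C(C)=CC[C@H]2[C@@](C)(CO[Si](C)(C)C(C)(C)C)C[C@H](O[Si](C)(C)C(C)(C)C)C[C@]12C
F7 | step 14 | corresponding C11 iodide | IC[C@H]1C(C)=CC[C@H]2[C@@](C)(CO[Si](C)(C)C(C)(C)C)C[C@H](O[Si](C)(C)C(C)(C)C)C[C@]12C
F8 | step 14 | ethyl 2-acetyl-3-(C9-yl)propanoate β-keto ester (α-carbon epimers) | CCOC(=O)C(C(C)=O)C[C@H]1C(C)=CC[C@H]2[C@@](C)(CO[Si](C)(C)C(C)(C)C)C[C@H](O[Si](C)(C)C(C)(C)C)C[C@]12C
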